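At late times the target drains into the isomer of the product until it holds 25.0% of what was made, so watch how much target stands when the clock stops.

common to all: substrate 0.18 M; enzyme 90 µM; time 2.0 min

| run | impurity |
|---|---|
| oak | 5.0 µM |
| larch | 10 µM |
| alder | 20 µM |
| cedar | 40 µM |
| elm | 80 µM |

    substrate + enzyme → target + enzyme, rate k1*[substrate]*[enzyme]/(1 + ([substrate]/Km1) + ([target]/Kp1)) (Km1 = 7.1 mM, Kp1 = 48 mM, k1 = 7600 L mol⁻¹ s⁻¹)
    enzyme + impurity → spent catalyst (k2 = 55000 L mol⁻¹ s⁻¹)
    target ⇌ isomer of the product (K3 = 3.0, k3 = 0.0080 s⁻¹)

- "hardly changes" means that all values lie within two and a half points (for a concentration: within two and a half percent of the largest)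
- run time (oak): 2.0 min

- amount of target at the end, in percent of the substrate charged for oak, larch, alder, cedar, elm, in this order
- how that number moves from the first to the last of them (hardly changes / rises all the way / rises, then falls / falls, then rises / falls all the way)

Two times matter: the run time, 2.0 min, and a clearing time. Take the impurity first. At the full enzyme charge it lives about 0.202 s, far shorter than the run. So count the working enzyme as its charge minus the impurity charge.

Now the substrate. At the start [substrate]/Km is 25.4, so the enzyme is saturated and the conversion runs at zero order. Its full speed is the rate constant times Km times [enzyme]. Work with the fraction of substrate left, which then falls on a straight line. For oak, the substrate charge over that full speed gives 0.654 min. Call this the clearing time: the time the surviving enzyme needs at full speed.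

Oak's clearing time is about a third of the run. The target term in the rate law has a ceiling of 3.75, its value with the whole charge standing as target, and this ceiling is smaller than the substrate term at the start. The target term slows the tail, so the clearing time is a floor.

The clearing time grows as the surviving enzyme shrinks. Cedar's is 1.11 min, shorter than the run but longer than oak's. Cedar's target is therefore made later and has less of the run to drain. Elm's is 5.56 min, longer than the run, so I expect 64.0% of elm's substrate left at the end. My reckoning stops there: it gives a rise, then a fall, but no row of numbers.

The forecast gives 51.6%, 52%, 53%, 56.3% and 22.7%, and its shape is rises, then falls. It holds that the surviving enzyme “is still enough to finish the substrate within 2 min in all runs except elm”.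

The simulation gives 52.2%, 52.7%, 53.9%, 58.0% and 23.0%, and the shape is rises, then falls. The row turns at an impurity charge of 51 µM, above cedar's and below elm's. Oak's clearing time of 0.654 min is shorter than 1.00 min, and at that time oak holds 1.64% of its substrate. Elm's clearing time of 5.56 min puts the fraction left at 1.00 min at 82.0%, and elm stands at 81.8% then. At 2.00 min elm holds 65.4% of its substrate.

All constants are made up.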